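**Retrosynthetic overview**
- Target 16 ← ortho-bromination at C5′ of ring B phenol 15 ← BCl3 debenzylation of 14 ← O-methylation of ring A phenol 13.
- Ring A of 13 ← inverse-demand Diels–Alder, CO2 extrusion and aromatization. The run C2(Br)–C3(H)–C4(Br)–C5(H) is C3–C6 of 3,5-dibromo-2-pyrone 3, and C1(O)–C6(O-aryl) is the alkene of the aryloxyketene methyl trimethylsilyl acetal 9.
- 9 ← ester 8 ← phenol 6 + methyl bromoacetate 7 ← 2-(benzyloxy)phenol 4; 3 ← coumalic acid 1.
- Ring B is bought as an arene. Ring A is the only ring made (step 5), and its two bromines and two oxygens arrive with the two components, so ring A is never halogenated and no aryl–oxygen coupling is run on a polybrominated arene.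

Key step: step 5

Remark on numbering and on one change of plan: ring A is C1 (OMe), C2 (Br), C3 (H), C4 (Br), C5 (H), C6 (O-aryl); ring B is C1′ (ether O), C2′ (Br), C3′ (H), C4′ (Br), C5′ (Br), C6′ (OH); the target is achiral. A mixed methyl silyl ketal is assumed to lose methanol rather than silanol on aromatization, so step 5 is planned to deliver the ring A phenol 13, which is methylated in step 6.

**Step 1**
Reactants: 1 coumalic acid
Product: 3 3,5-dibromo-2H-pyran-2-one, via 5-bromo-2H-pyran-2-one 2 (not isolated)
Conditions: NBS (2.5 equiv), LiOAc, MeCN–H2O (9:1), rt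
Reagents that add atoms: N-bromosuccinimide, O=C1CCC(=O)N1Br
Why: Carboxylate-assisted ipso-bromodecarboxylation (Hunsdiecker-type) at C5 followed by electrophilic bromination (addition–elimination) at C3 is the established one-flask entry to this dibromopyrone.

**Step 2**
Reactants: 4 2-(benzyloxy)phenol
Product: 6 2-(benzyloxy)-4,6-dibromophenol, via 2-(benzyloxy)-6-bromophenol 5 (not isolated)
Conditions: NBS (2.1 equiv), iPr2NH (0.2 equiv), CH2Cl2, 0 °C → rt, dark
Reagents that add atoms: N-bromosuccinimide, O=C1CCC(=O)N1Br
Why: In this amine-mediated electrophilic aromatic bromination the N-bromo species is delivered by the hydrogen-bonded phenol, so substitution should occur ortho (C6) and then para (C4) to the free OH, overriding the weaker benzyloxy director.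

**Step 3**
Reactants: 6 2-(benzyloxy)-4,6-dibromophenol; 7 methyl bromoacetate
Product: 8 methyl [2-(benzyloxy)-4,6-dibromophenoxy]acetate
Conditions: K2CO3, acetone, reflux
Reagents that add atoms: none
Why: Williamson ether synthesis of an acidic dibromophenoxide with a reactive α-halo ester, which tolerates the two ortho substituents.

**Step 4**
Reactants: 8 methyl [2-(benzyloxy)-4,6-dibromophenoxy]acetate
Product: 9 1-(benzyloxy)-3,5-dibromo-2-{[2-methoxy-2-(trimethylsilyloxy)ethenyl]oxy}benzene (E/Z mixture)
Conditions: LiN(SiMe3)2, THF, −78 °C; then Me3SiCl/Et3N, −78 °C → rt; pentane, filtration under argon, used crude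
Reagents that add atoms: chlorotrimethylsilane, C[Si](C)(C)Cl
Why: Ester enolization and O-silylation (silyl ketene acetal formation) as in glycolate Ireland–Claisen practice; the amide base is strong enough for the α-aryloxy ester but should not metalate the aryl C–H flanked by two bromines, and the alkene geometry is irrelevant.

**Step 5**
Reactants: 3 3,5-dibromo-2H-pyran-2-one; 9 1-(benzyloxy)-3,5-dibromo-2-{[2-methoxy-2-(trimethylsilyloxy)ethenyl]oxy}benzene
Product: 13 2-[2-(benzyloxy)-4,6-dibromophenoxy]-4,6-dibromophenol, via bridged lactone 10 (not isolated), via cyclohexadiene ketal 11 (not isolated), via aryl trimethylsilyl ether 12 (not isolated)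
Conditions: toluene, 110 → 140 °C, sealed tube; then 1 M HCl, THF, rt
Reagents that add atoms: none
Why: The electron-poor pyrone 3 serves as diene and the electron-rich alkene of 9 as dienophile in a thermal, strongly asynchronous inverse-demand [4+2] cycloaddition to bridged lactone 10; the closest known reaction type is the pyrone–ketene acetal arene synthesis (coumalates or 3-carbomethoxy-2-pyrone with 1,1-dimethoxyethylene). Retro-[4+2] loss of CO2 from 10 leaves cyclohexadiene 11, which aromatizes by ionization at the mixed ketal carbon and loss of the neighbouring C–H; by analogy with mixed methyl silyl vinylketene acetals, methanol should leave and the silyloxy oxygen stay, so aryl silyl ether 12 and, after dilute acid, phenol 13 are expected. Ring A is therefore closed by an intermolecular cycloaddition that forms C1–C2 and C5–C6 in one operation, not by a cyclization, and the four transient stereocentres of 10 vanish on aromatization, so no stereocontrol is needed. The selectivity required is regiochemical: the two oxygen donors on the acetal carbon make the aryloxy-bearing carbon the nucleophilic end, which should bond to C6 of the pyrone (the δ-position of the unsaturated lactone) while the acetal carbon bonds to C3, placing the oxygenated C1 next to C2–Br and para to C4–Br. Should part of 11 lose trimethylsilanol instead, what forms is anisole 14 itself, which passes through step 6 unchanged together with 13.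

**Step 6**
Reactants: 13 2-[2-(benzyloxy)-4,6-dibromophenoxy]-4,6-dibromophenol
Product: 14 1-(benzyloxy)-3,5-dibromo-2-(3,5-dibromo-2-methoxyphenoxy)benzene
Conditions: MeI, K2CO3, DMF, rt
Reagents that add atoms: iodomethane, CI
Why: Williamson O-methylation of an acidic dibromophenol, under which the benzyl ether, diaryl ether and aryl bromides are inert.

**Step 7**
Reactants: 14 1-(benzyloxy)-3,5-dibromo-2-(3,5-dibromo-2-methoxyphenoxy)benzene
Product: 15 3,5-dibromo-2-(3,5-dibromo-2-methoxyphenoxy)phenol
Conditions: BCl3, C6HMe5, CH2Cl2, −78 °C; then H2O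
Reagents that add atoms: none
Why: Lewis acid debenzylation in which pentamethylbenzene traps the benzyl cation (Friedel–Crafts); at −78 °C the aryl methyl ether should survive, and hydrogenolysis is avoided because of the aryl bromides.

**Step 8**
Reactants: 15 3,5-dibromo-2-(3,5-dibromo-2-methoxyphenoxy)phenol
Product: 16 2,3,5-tribromo-6-(3,5-dibromo-2-methoxyphenoxy)phenol (CNP0282108.0)
Conditions: NBS (1.0 equiv), iPr2NH (0.1 equiv), CH2Cl2, 0 °C
Reagents that add atoms: N-bromosuccinimide, O=C1CCC(=O)N1Br
Why: Amine-mediated ortho-selective electrophilic bromination of the phenol should go to C5′, the only free ortho carbon, because the para carbon C3′ is shielded between two bromines and ring A has no free position ortho or para to an oxygen.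

**Compound list**
1 | coumalic acid (2-oxo-2H-pyran-5-carboxylic acid) | O=C(O)c1ccc(=O)oc1 | starting material
2 | 5-bromo-2H-pyran-2-one | O=c1ccc(Br)co1 | intermediate
3 | 3,5-dibromo-2H-pyran-2-one | O=c1occ(Br)cc1Br | intermediate
4 | 2-(benzyloxy)phenol | Oc1ccccc1OCc1ccccc1 | starting material
5 | 2-(benzyloxy)-6-bromophenol | Oc1c(Br)cccc1OCc1ccccc1 | intermediate
6 | 2-(benzyloxy)-4,6-dibromophenol | Oc1c(Br)cc(Br)cc1OCc1ccccc1 | intermediate
7 | methyl bromoacetate | COC(=O)CBr | starting material
8 | methyl [2-(benzyloxy)-4,6-dibromophenoxy]acetate | COC(=O)COc1c(Br)cc(Br)cc1OCc1ccccc1 | intermediate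
9 | 1-(benzyloxy)-3,5-dibromo-2-{[2-methoxy-2-(trimethylsilyloxy)ethenyl]oxy}benzene (E/Z mixture) | COC(O[Si](C)(C)C)=COc1c(Br)cc(Br)cc1OCc1ccccc1 | intermediate
10 | 6-[2-(benzyloxy)-4,6-dibromophenoxy]-4,7-dibromo-5-methoxy-5-(trimethylsilyloxy)-2-oxabicyclo[2.2.2]oct-7-en-3-one (racemic, mixture of diastereomers at C5 and C6) | O=C1OC2C(Br)=CC1(Br)C(OC)(O[Si](C)(C)C)C2Oc3c(Br)cc(Br)cc3OCc3ccccc3 | intermediate
11 | 1-(benzyloxy)-3,5-dibromo-2-{[3,5-dibromo-6-methoxy-6-(trimethylsilyloxy)cyclohexa-2,4-dien-1-yl]oxy}benzene (racemic, mixture of diastereomers) | BrC1=CC(Br)=CC(Oc2c(Br)cc(Br)cc2OCc2ccccc2)C1(OC)O[Si](C)(C)C | intermediate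
12 | {2-[2-(benzyloxy)-4,6-dibromophenoxy]-4,6-dibromophenoxy}trimethylsilane | C[Si](C)(C)Oc1c(Br)cc(Br)cc1Oc1c(Br)cc(Br)cc1OCc1ccccc1 | intermediate
13 | 2-[2-(benzyloxy)-4,6-dibromophenoxy]-4,6-dibromophenol | Oc1c(Br)cc(Br)cc1Oc1c(Br)cc(Br)cc1OCc1ccccc1 | intermediate
14 | 1-(benzyloxy)-3,5-dibromo-2-(3,5-dibromo-2-methoxyphenoxy)benzene | COc1c(Br)cc(Br)cc1Oc1c(Br)cc(Br)cc1OCc1ccccc1 | intermediate
15 | 3,5-dibromo-2-(3,5-dibromo-2-methoxyphenoxy)phenol | COc1c(Br)cc(Br)cc1Oc1c(Br)cc(Br)cc1O | intermediate
16 | 2,3,5-tribromo-6-(3,5-dibromo-2-methoxyphenoxy)phenol | COc1c(Br)cc(Br)cc1Oc1c(Br)cc(Br)c(Br)c1O | target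

**Step count**
Total: 8 steps. Longest linear sequence: 7 steps (steps 2–8 from 2-(benzyloxy)phenol); step 1 is a one-step branch.

**Steps most likely to fail**

Step 5. The hindered β-aryloxy ketene acetal may add to C6 of the pyrone in a conjugate (Mukaiyama–Michael) sense without ring closure. It may also undergo O-to-C silyl migration or hydrolysis before it reacts, or the bridged lactone may resist CO2 extrusion. The fallback builds the diaryl ether first and brominates ring A afterwards. It sets out from compound 6, which is heated with commercial 2-fluorobenzaldehyde (O=Cc1ccccc1F) and K2CO3 in DMAc at 130 °C in a nucleophilic aromatic substitution to give 2-[2-(benzyloxy)-4,6-dibromophenoxy]benzaldehyde F1. Baeyer–Villiger oxidation with mCPBA in CH2Cl2 should give 2-[2-(benzyloxy)-4,6-dibromophenoxy]phenyl formate F2, which is cleaved with K2CO3 in MeOH to 2-[2-(benzyloxy)-4,6-dibromophenoxy]phenol F3. Dibromination ortho and para to the free OH (NBS 2 equiv, iPr2NH cat., CH2Cl2; ring B is deactivated) rejoins the route at compound 13.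

Step 8. Bromination may occur at the para carbon C3′ or run on to a second substitution. The fallback replaces the substrate-controlled substitution by a directed C–H functionalization. It sets out from compound 15, which is acylated with Me2NCOCl and K2CO3 in MeCN to 3,5-dibromo-2-(3,5-dibromo-2-methoxyphenoxy)phenyl dimethylcarbamate F4. Carbamate-directed ortho C–H palladation and bromination (catalytic Pd(OAc)2, divalent palladium, with NBS and TsOH in MeCN) can reach only C5′ and should give 2,3,5-tribromo-6-(3,5-dibromo-2-methoxyphenoxy)phenyl dimethylcarbamate F5. Hydrolysis with KOH in aqueous EtOH at reflux, then acidification, comes back to the route at compound 16.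

Step 2. The benzyloxy group may compete as director (attack at C5, para to OBn), which would give regioisomeric dibromides that are hard to separate. The fallback buys the bromine pattern. It sets out from compound 7, which alkylates commercial 3,5-dibromo-2-hydroxybenzaldehyde (O=Cc1cc(Br)cc(Br)c1O) with K2CO3 in DMF at rt to give methyl (2,4-dibromo-6-formylphenoxy)acetate F6. Baeyer–Villiger oxidation with mCPBA in CH2Cl2 should give methyl [2,4-dibromo-6-(formyloxy)phenoxy]acetate F7, and brief K2CO3/MeOH at 0 °C releases methyl (2,4-dibromo-6-hydroxyphenoxy)acetate F8. F8 is benzylated at once (BnBr, K2CO3, DMF) to rejoin the route at compound 8, so that steps 2 and 3 are bypassed.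

**Further compounds**
F1 | step 5 | 2-[2-(benzyloxy)-4,6-dibromophenoxy]benzaldehyde | O=Cc1ccccc1Oc1c(Br)cc(Br)cc1OCc1ccccc1
F2 | step 5 | 2-[2-(benzyloxy)-4,6-dibromophenoxy]phenyl formate | O=COc1ccccc1Oc1c(Br)cc(Br)cc1OCc1ccccc1
F3 | step 5 | 2-[2-(benzyloxy)-4,6-dibromophenoxy]phenol | Oc1ccccc1Oc1c(Br)cc(Br)cc1OCc1ccccc1
F4 | step 8 | 3,5-dibromo-2-(3,5-dibromo-2-methoxyphenoxy)phenyl dimethylcarbamate | COc1c(Br)cc(Br)cc1Oc1c(Br)cc(Br)cc1OC(=O)N(C)C
F5 | step 8 | 2,3,5-tribromo-6-(3,5-dibromo-2-methoxyphenoxy)phenyl dimethylcarbamate | COc1c(Br)cc(Br)cc1Oc1c(Br)cc(Br)c(Br)c1OC(=O)N(C)C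
F6 | step 2 | methyl (2,4-dibromo-6-formylphenoxy)acetate | COC(=O)COc1c(Br)cc(Br)cc1C=O
F7 | step 2 | methyl [2,4-dibromo-6-(formyloxy)phenoxy]acetate | COC(=O)COc1c(Br)cc(Br)cc1OC=O
F8 | step 2 | methyl (2,4-dibromo-6-hydroxyphenoxy)acetate | COC(=O)COc1c(Br)cc(Br)cc1O
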